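12.1 mM of product stood in the east run at 30.0 min, and 11.7 mM in the south-east run, from charges of 13 mM and 30 mM of solid substrate. The two differ by 0.400 mM, less than the 0.600 mM that one south-east reading scatters. So a quick number can be solved at these two ends of the charge and joined.

in all of them: gas phase 1.1 mM (held); free catalyst 40 µM
- east: solid substrate 0.013 M; impurity 19 µM; run made earlier
- south-east: solid substrate 0.030 M; impurity 19 µM; run made earlier
- north-west: solid substrate 0.020 M; impurity 28 µM; run made earlier
- flask: solid substrate 0.020 M; impurity 19 µM; time 30 min

| run | time / min | product / % | solid substrate / % |
|---|---|---|---|
| east | 4.00 | 8 | 79 |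
| east | 10.0 | 30 | 59 |
| east | 20.0 | 65 | 25 |
| east | 30.0 | 93 | 1 |
| south-east | 2.50 | 1 | 94 |
| south-east | 6.00 | 7 | 87 |
| south-east | 12.0 | 19 | 77 |
| south-east | 30.0 | 39 | 52 |
| north-west | 2.50 | 2 | 93 |
| north-west | 6.00 | 7 | 85 |
| north-west | 12.0 | 15 | 71 |
| north-west | 30.0 | 46 | 47 |

(each reading ± 2 percentage points)

- given per volume of solution although it is solid: solid substrate
- at the start none of the gas phase is in solution
- at the start none of the solid substrate is in solution

- oak: doubling the dissolution coefficient of the solid substrate, all else as stated
- cedar: doubling the solubility of the solid substrate, all else as stated
- maple: doubling the amount of free catalyst, all else as stated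
- elm: doubling the transfer coefficient of the gas phase, all else as stated

- amount of product at 30 min, in percent of the solid substrate charged
- the change that raises the amount of product at 30 min, in percent of the solid substrate charged most ("none" if none brings more than 2 percentage points) (oak / cedar / maple / elm / none)
- amount of product at 30 min, in percent of the solid substrate charged, after cedar

Let W be the output, the concentration of product standing at 30.0 min in a run, with catalyst, impurity and gas held as in those two runs:

W = mean of east and south-east = 11.9 mM

y = W / charge = 59.5%

W holds for that impurity: with 28 µM of it the north-west run read 9.20 mM, less than W.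

My reckoning for the changes assumes that dissolved substrate is used pseudo-first-order. Doubling its solubility then doubles W; the other changes are not reckoned here:

W doubled = 23.8 mM, above the 20 mM charged

So I commit to cedar, with nearly all of the charge as product.

The forecast gives 60% (54% to 66%), cedar, and 82% (68% to 95%) after it, saying “Possible gas limitation caps this”; my figure after cedar lies higher.

The flask gives 64.9%, and cedar is the best change. Starting material stood at 7.18% of the charge at 15.0 min and 7.18% at 30.0 min, when it was made 1.00 times as fast as it was used up. As an output the flask holds 13.0 mM; doubled, that is 26.0 mM, above the charge, and cedar gives 99.3%.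

    gas phase ⇌ dissolved gas, rate k1*(csat - [dissolved gas]) (kL = 0.130 /s)
    starting material + dissolved gas + free catalyst → free catalyst + product (k = 6.05 × 10⁵ /M²/s)
    solid substrate ⇌ starting material, rate k3*(cs3 - [starting material]) while solid is left; crystals form when [starting material] > cs3 (solubility = 2.90 mM, k = 0.00519 /s)
    free catalyst ⇌ dormant form (K = 1.50, k = 0.0309 /s)
    free catalyst + impurity → spent catalyst (k = 31100 /M/s)

The neighbour flask charged with 0.050 M of solid substrate gets from this output 26.0% of its charge. Computed, it gives 26.0%.

(The numbers in the tables stem from a simulated flask for substances that don't exist; noise was put on by code.)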